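**Retrosynthetic overview**

- The target (cyclohexane locants: C1 carries the acrylic acid, C2 the free OH, C3 the hydroxypropenyl group, C4 methyl and ethenyl, C5 is CH2, C6 carries the acyloxy group) comes from a two-stage deprotection of the ester made by acylating the C6–OH of a triene alcohol with an (R)-acetonide acid from the glycerate chiral pool.
- The cis-1,4 pair ethenyl (on C4) and acrylate (on C1) is one latent etheno bridge: ring-opening ethenolysis of a bicyclo[2.2.2]oct-2-ene-2-carboxylate releases both at once.
- Enabling feature: C4–C5–C6–C1 of the cyclohexane, the ethenyl CH on C4 and the acrylate α-carbon on C1 are the six carbons of a benzene ring (a 5-methylprotocatechuate: arene methyl = C4 methyl, carboxyl = acid carboxyl, phenol O = C6–O). C2 and C3 are the two carbons of an (E)-silyl enol ether hung on the C5 oxygen through an O–CH2–C(=CH2) arm that later is the hydroxypropenyl group.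
- Key disconnection: bonds C1–C2 and C3–C4 together, by enantioselective oxidative dearomatization to a masked o-benzoquinone and intramolecular inverse-demand Diels–Alder reaction; SmI2 then deletes both C5 oxygens (freeing the CH2OH) and borohydride sets C6.
- Ring order: benzene ring (bought) → cyclohexane ring, temporary 2-oxa six-membered tether ring and etheno bridge (all in the key step) → tether ring opened (SmI2) → etheno bridge opened (metathesis).

Key step: step 8

Remark: the sense of induction of the chiral iodane is not predictable for this substrate; the (R,R)-reagent is assumed to give the (4S)-ketal of 12, and the (S,S)-reagent would be used if the opposite sense is found.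

Remark: the target is a γ-hydroxy acid with the hydroxyl cis to the acrylic acid, so the end game avoids acid once that hydroxyl is free.

**Step 1**
Reactants: 1 4-hydroxy-3-methylbenzoic acid
Product: 2 2-(trimethylsilyl)ethyl 4-hydroxy-3-methylbenzoate
Conditions: Me3SiCH2CH2OH, PPh3, DIAD, THF, 0 °C to rt
Reagents that add atoms: 2-(trimethylsilyl)ethanol, C[Si](C)(C)CCO
Why: Mitsunobu esterification, in which the carboxylic acid, far more acidic than the phenol, is the pronucleophile, so the fluoride-labile ester should form without phenol protection.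

**Step 2**
Reactants: 2 2-(trimethylsilyl)ethyl 4-hydroxy-3-methylbenzoate
Product: 3 2-(trimethylsilyl)ethyl 3-formyl-4-hydroxy-5-methylbenzoate
Conditions: MgCl2, Et3N, (CH2O)n, MeCN, reflux; aq. HCl work-up
Reagents that add atoms: paraformaldehyde (as formaldehyde), C=O
Why: Magnesium phenoxide-directed ortho-formylation (Casnati–Skattebøl type) can only occur at the single free position ortho to the hydroxyl.

**Step 3**
Reactants: 3 2-(trimethylsilyl)ethyl 3-formyl-4-hydroxy-5-methylbenzoate
Product: 4 2-(trimethylsilyl)ethyl 3,4-dihydroxy-5-methylbenzoate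
Conditions: 30% H2O2, NaOH, THF/H2O, 0 °C to rt; pH 5 buffer
Reagents that add atoms: hydrogen peroxide, OO
Why: Dakin oxidation (aryl migration in the peroxide adduct of the o-hydroxybenzaldehyde, then formate cleavage) should replace the formyl group by hydroxyl.

**Step 4**
Reactants: 5 2,2-dimethoxyacetaldehyde (60% in water); 6 ethyl 2-(triphenyl-λ5-phosphanylidene)propanoate
Product: 7 ethyl (2E)-4,4-dimethoxy-2-methylbut-2-enoate
Conditions: CH2Cl2, rt
Reagents that add atoms: none
Why: Wittig olefination with a stabilized ylide should give the (E)-trisubstituted enoate, with the acetal carbon cis to the methyl group.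

**Step 5**
Reactants: 7 ethyl (2E)-4,4-dimethoxy-2-methylbut-2-enoate
Product: 8 ethyl (2E)-2-methyl-4-oxobut-2-enoate
Conditions: 1 M HCl, THF, rt
Reagents that add atoms: water, O
Why: Acid-catalysed acetal hydrolysis should unmask the conjugated aldehyde without touching the ester or the alkene geometry.

**Step 6**
Reactants: 8 ethyl (2E)-2-methyl-4-oxobut-2-enoate
Product: 10 (3E)-2-methylidene-4-[(triisopropylsilyl)oxy]but-3-en-1-ol, via silyl dienol ether ester 9 (not isolated)
Conditions: i-Pr3SiOTf, Et3N, Et2O, −78 to −20 °C; then i-Bu2AlH, −78 °C; aq. KNaC4H4O6 work-up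
Reagents that add atoms: triisopropylsilyl trifluoromethanesulfonate, CC(C)[Si](OS(=O)(=O)C(F)(F)F)(C(C)C)C(C)C
Why: Vinylogous soft enolization (only the methyl group carries γ-hydrogens) should give the (1E)-1-silyloxy-1,3-diene, and 1,2-reduction of the ester with i-Bu2AlH at low temperature follows before the push–pull diene can dimerize.

**Step 7**
Reactants: 4 2-(trimethylsilyl)ethyl 3,4-dihydroxy-5-methylbenzoate; 10 (3E)-2-methylidene-4-[(triisopropylsilyl)oxy]but-3-en-1-ol
Product: 11 2-(trimethylsilyl)ethyl 3-hydroxy-5-methyl-4-({(3E)-2-methylidene-4-[(triisopropylsilyl)oxy]but-3-en-1-yl}oxy)benzoate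
Conditions: PPh3, DIAD, THF, 0 °C
Reagents that add atoms: none
Why: Mitsunobu etherification should alkylate the more acidic hydroxyl para to the ester, as in 4-O-alkylations of gallates and protocatechuates, under neutral conditions that spare the silyl dienol ether.

**Step 8**
Reactants: 11 2-(trimethylsilyl)ethyl 3-hydroxy-5-methyl-4-({(3E)-2-methylidene-4-[(triisopropylsilyl)oxy]but-3-en-1-yl}oxy)benzoate
Product: 13 tricyclic adduct: 2-(trimethylsilyl)ethyl 8-methoxy-4-methyl-7-oxo-6-[(triisopropylsilyl)oxy]bicyclo[2.2.2]oct-2-ene-2-carboxylate in which the second C8 oxygen is tied to C5 through O–CH2–C(=CH2) (C6–OSi syn, C5 arm and tether oxygen anti to the C2=C3 bridge), via masked o-benzoquinone 12 (not isolated)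
Conditions: (2R,2'R)-2,2'-[(2-iodo-1,3-phenylene)bis(oxy)]bis[N-(2,4,6-trimethylphenyl)propanamide] (1.2 equiv), mCPBA (1.1 equiv), AcOH, CH2Cl2, rt (λ3-iodane preformed, no peracid left); then 11, MeOH, −40 °C; then 25 °C
Reagents that add atoms: methanol, CO
Why: Proposed new method: the phenol of 11 exchanges onto the preformed chiral aryl-λ3-iodane and methanol attacks the ring carbon that carries the alkoxy arm inside the chiral pocket, expelling the iodoarene and giving the mixed-ketal masked o-benzoquinone 12 with an (S)-ketal carbon; the tethered (E)-silyl enol ether (HOMO) then adds across the two termini of the electron-poor cyclohexadienone (LUMO) in an intramolecular inverse-electron-demand Diels–Alder reaction. The closest known reaction types are the enantioselective dearomatization of phenols with oxygen nucleophiles by chiral aryl-λ3-iodanes (oxidative spirolactonization, hydroxylative dearomatization, with cycloaddition trapping of the dienones) and the PhI(OAc)2/alcohol oxidation of 2-alkoxyphenols followed by intramolecular Diels–Alder reaction of alkenyl mixed ketals; new is enantiocontrol in an intermolecular methanol capture that gives an acyclic mixed ketal. Both new rings, the carbocyclic six-membered ring that becomes the target's cyclohexane and the 2-oxa six-membered tether ring, close in the same suprafacial [4+2] cycloaddition. The temporary ketal stereocenter is set by the reagent; its oxygen arm reaches only one face of the diene, which fixes both bridgeheads (the methyl-bearing quaternary carbon and the CH next to the ketone); the three-atom arm holds the dienophile carbon that carries it anti to the new etheno bridge; and the E geometry then places the silyloxy group on the neighbouring carbon syn to that bridge. The step needs periselectivity for the enol ether C=C over the 1,1-disubstituted C=C of the arm and over dimerization: the enol ether β-carbon has the large HOMO coefficient and meets the methyl-bearing diene terminus with the large LUMO coefficient, the alternative mode would join two fully substituted carbons, and the ring methyl group slows dimerization.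

**Step 9**
Reactants: 13 tricyclic adduct
Product: 14 2-(trimethylsilyl)ethyl 5-(3-hydroxyprop-1-en-2-yl)-4-methyl-7-oxo-6-[(triisopropylsilyl)oxy]bicyclo[2.2.2]oct-2-ene-2-carboxylate (C6–OSi syn, C5 side chain anti to the C2=C3 bridge)
Conditions: SmI2, THF/MeOH, −78 °C
Reagents that add atoms: none
Why: Twofold SmI2 reduction of an α-alkoxy ketone (ketyl, β-elimination of alkoxide, protonation of the samarium enolate) should strip both ketal oxygens, which opens the tether ring and frees the primary allylic alcohol; the other α-carbon is a bridgehead and cannot epimerize.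

**Step 10**
Reactants: 14 keto alcohol
Product: 15 2-(trimethylsilyl)ethyl 5-[3-(tert-butyldimethylsilyloxy)prop-1-en-2-yl]-4-methyl-7-oxo-6-[(triisopropylsilyl)oxy]bicyclo[2.2.2]oct-2-ene-2-carboxylate
Conditions: TBSCl, imidazole, CH2Cl2, 0 °C
Reagents that add atoms: tert-butyldimethylsilyl chloride, CC(C)(C)[Si](C)(C)Cl
Why: Standard silylation of the only hydroxyl group keeps it out of the later esterification.

**Step 11**
Reactants: 15 silyl-protected ketone
Product: 16 2-(trimethylsilyl)ethyl 5-[3-(tert-butyldimethylsilyloxy)prop-1-en-2-yl]-7-hydroxy-4-methyl-6-[(triisopropylsilyl)oxy]bicyclo[2.2.2]oct-2-ene-2-carboxylate (7-OH anti to the C2=C3 bridge, on the side of the C5–C6 bridge)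
Conditions: NaBH4, MeOH/THF, −40 to 0 °C
Reagents that add atoms: none
Why: Substrate-controlled borohydride reduction: hydride should enter from the face of the flat etheno bridge, away from the C5–C6 bridge whose C6–H and C5 side chain shield the other face, which sets the carbinol center with the configuration of C6 in the target.

**Step 12**
Reactants: 16 bicyclic alcohol
Product: 17 2-(trimethylsilyl)ethyl 2-{4-ethenyl-6-hydroxy-4-methyl-3-[3-(tert-butyldimethylsilyloxy)prop-1-en-2-yl]-2-[(triisopropylsilyl)oxy]cyclohexyl}prop-2-enoate (ring configuration as in the target)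
Conditions: second-generation Hoveyda–Grubbs catalyst [RuCl2(H2IMes)(=CH-C6H4-2-O-i-Pr)] (cat.), ethene (5 bar), toluene, 60 °C
Reagents that add atoms: ethene, C=C
Why: Ring-opening cross-metathesis with ethene, driven by release of bicyclic strain and excess ethene, should turn the bridge CH into the ethenyl group on the quaternary carbon and the ester-bearing bridge carbon into the acrylate, cis-1,4 by construction; no stereocenter changes and the 1,1-disubstituted alkene is inert.

**Step 13**
Reactants: 18 methyl (4S)-2,2-dimethyl-1,3-dioxolane-4-carboxylate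
Product: 20 (4R)-4-ethynyl-2,2-dimethyl-1,3-dioxolane, via glyceraldehyde acetonide 19 (not isolated)
Conditions: i-Bu2AlH, CH2Cl2, −78 °C; then MeOH, K2CO3, dimethyl (1-diazo-2-oxopropyl)phosphonate, 0 °C to rt
Reagents that add atoms: dimethyl (1-diazo-2-oxopropyl)phosphonate, COP(=O)(OC)C(=[N+]=[N-])C(C)=O
Why: Half-reduction of the ester and Seyferth–Gilbert homologation with the Ohira–Bestmann reagent should give the alkyne with the stereocenter untouched (the descriptor changes from S to R only through the priority rules).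

**Step 14**
Reactants: 20 (4R)-4-ethynyl-2,2-dimethyl-1,3-dioxolane
Product: 21 methyl 2-[(4R)-2,2-dimethyl-1,3-dioxolan-4-yl]prop-2-enoate
Conditions: Pd(OAc)2 (cat.), 2-(diphenylphosphino)pyridine, MeSO3H (cat.), CO (20 bar), MeOH, N-methylpyrrolidone, 45 °C
Reagents that add atoms: carbon monoxide, [C-]#[O+]; methanol, CO
Why: Palladium hydride-catalysed Markovnikov (branched) methoxycarbonylation of a terminal alkyne with the 2-pyridylphosphine ligand should give the 2-substituted acrylate; the basic ligand buffers the acid co-catalyst so that the acetonide survives.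

**Step 15**
Reactants: 21 methyl 2-[(4R)-2,2-dimethyl-1,3-dioxolan-4-yl]prop-2-enoate
Product: 22 2-[(4R)-2,2-dimethyl-1,3-dioxolan-4-yl]prop-2-enoic acid
Conditions: LiOH, THF/H2O, 0 °C; then 1 M HCl to pH 3–4
Reagents that add atoms: lithium hydroxide, [Li+].[OH-]
Why: Saponification of the methyl ester; the acetonide is stable to base and to the brief, mildly acidic work-up.

**Step 16**
Reactants: 17 triene alcohol; 22 2-[(4R)-2,2-dimethyl-1,3-dioxolan-4-yl]prop-2-enoic acid
Product: 23 fully protected target: the C6 ester of 17 with acid 22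
Conditions: 22, 2,4,6-trichlorobenzoyl chloride, Et3N, toluene, rt; then 17, DMAP, 40 °C
Reagents that add atoms: none
Why: Yamaguchi esterification through the mixed anhydride should acylate the single free secondary hydroxyl with retention at the carbinol carbon.

**Step 17**
Reactants: 23 fully protected target
Product: 24 2-(trimethylsilyl)ethyl ester, triisopropylsilyl ether of the target (side-chain diol and primary allylic alcohol free)
Conditions: AcOH/THF/H2O (3:1:1), 40 °C
Reagents that add atoms: none
Why: Mild acid hydrolysis should remove the acetonide and the primary silyl ether while the hindered secondary triisopropylsilyl ether and the silylethyl ester stay, so the ring hydroxyl cis to the ester is still masked and cannot lactonize under acid.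

**Step 18**
Reactants: 24 partly deprotected ester
Product: 25 2-[(1S,2S,3S,4R,6S)-6-{[(3R)-3,4-dihydroxy-2-methylidenebutanoyl]oxy}-4-ethenyl-2-hydroxy-3-(3-hydroxyprop-1-en-2-yl)-4-methylcyclohexyl]prop-2-enoic acid (target)
Conditions: Bu4NF, AcOH, THF, 0 °C to rt; pH 6 phosphate buffer work-up
Reagents that add atoms: none
Why: Fluoride-induced fragmentation of the 2-silylethyl ester should come first and give the carboxylate, which does not lactonize, and the same buffered fluoride then cleaves the silyl ether; buffering suppresses alkoxide-driven acyl transfer.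

**Compound list**

1 | 4-hydroxy-3-methylbenzoic acid | Cc1cc(C(=O)O)ccc1O | starting material
2 | 2-(trimethylsilyl)ethyl 4-hydroxy-3-methylbenzoate | C[Si](C)(C)CCOC(=O)c1ccc(O)c(C)c1 | intermediate
3 | 2-(trimethylsilyl)ethyl 3-formyl-4-hydroxy-5-methylbenzoate | C[Si](C)(C)CCOC(=O)c1cc(C)c(O)c(C=O)c1 | intermediate
4 | 2-(trimethylsilyl)ethyl 3,4-dihydroxy-5-methylbenzoate | C[Si](C)(C)CCOC(=O)c1cc(C)c(O)c(O)c1 | intermediate
5 | 2,2-dimethoxyacetaldehyde | COC(OC)C=O | starting material
6 | ethyl 2-(triphenyl-λ5-phosphanylidene)propanoate | CCOC(=O)C(C)=P(c1ccccc1)(c1ccccc1)c1ccccc1 | starting material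
7 | ethyl (2E)-4,4-dimethoxy-2-methylbut-2-enoate | CCOC(=O)/C(C)=C/C(OC)OC | intermediate
8 | ethyl (2E)-2-methyl-4-oxobut-2-enoate | CCOC(=O)/C(C)=C/C=O | intermediate
9 | ethyl (3E)-2-methylidene-4-[(triisopropylsilyl)oxy]but-3-enoate | CCOC(=O)C(=C)/C=C/O[Si](C(C)C)(C(C)C)C(C)C | intermediate (not isolated)
10 | (3E)-2-methylidene-4-[(triisopropylsilyl)oxy]but-3-en-1-ol | OCC(=C)/C=C/O[Si](C(C)C)(C(C)C)C(C)C | intermediate
11 | 2-(trimethylsilyl)ethyl 3-hydroxy-5-methyl-4-({(3E)-2-methylidene-4-[(triisopropylsilyl)oxy]but-3-en-1-yl}oxy)benzoate | C[Si](C)(C)CCOC(=O)c1cc(O)c(OCC(=C)/C=C/O[Si](C(C)C)(C(C)C)C(C)C)c(C)c1 | intermediate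
12 | 2-(trimethylsilyl)ethyl (4S)-4-methoxy-5-methyl-4-({(3E)-2-methylidene-4-[(triisopropylsilyl)oxy]but-3-en-1-yl}oxy)-3-oxocyclohexa-1,5-diene-1-carboxylate (masked o-benzoquinone) | C1=C(C)[C@](OC)(OCC(=C)/C=C/O[Si](C(C)C)(C(C)C)C(C)C)C(=O)C=C1C(=O)OCC[Si](C)(C)C | intermediate (not isolated)
13 | tricyclic adduct (bicyclo[2.2.2]oct-2-ene-2-carboxylate; 4-methyl, 7-oxo, 8-methoxy, 6-silyloxy syn to the C2=C3 bridge, C8–O–CH2–C(=CH2)–C5 tether ring) | C1[C@@]2(C)[C@](OC)(O3)C(=O)[C@@H](C=1C(=O)OCC[Si](C)(C)C)[C@@H](O[Si](C(C)C)(C(C)C)C(C)C)[C@@H]2C(=C)C3 | intermediate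
14 | 2-(trimethylsilyl)ethyl 5-(3-hydroxyprop-1-en-2-yl)-4-methyl-7-oxo-6-[(triisopropylsilyl)oxy]bicyclo[2.2.2]oct-2-ene-2-carboxylate | C1[C@@]2(C)CC(=O)[C@@H](C=1C(=O)OCC[Si](C)(C)C)[C@@H](O[Si](C(C)C)(C(C)C)C(C)C)[C@@H]2C(=C)CO | intermediate
15 | 2-(trimethylsilyl)ethyl 5-[3-(tert-butyldimethylsilyloxy)prop-1-en-2-yl]-4-methyl-7-oxo-6-[(triisopropylsilyl)oxy]bicyclo[2.2.2]oct-2-ene-2-carboxylate | C1[C@@]2(C)CC(=O)[C@@H](C=1C(=O)OCC[Si](C)(C)C)[C@@H](O[Si](C(C)C)(C(C)C)C(C)C)[C@@H]2C(=C)CO[Si](C)(C)C(C)(C)C | intermediate
16 | 2-(trimethylsilyl)ethyl 5-[3-(tert-butyldimethylsilyloxy)prop-1-en-2-yl]-7-hydroxy-4-methyl-6-[(triisopropylsilyl)oxy]bicyclo[2.2.2]oct-2-ene-2-carboxylate (7-OH anti to the C2=C3 bridge) | C1[C@@]2(C)C[C@H](O)[C@@H](C=1C(=O)OCC[Si](C)(C)C)[C@@H](O[Si](C(C)C)(C(C)C)C(C)C)[C@@H]2C(=C)CO[Si](C)(C)C(C)(C)C | intermediate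
17 | 2-(trimethylsilyl)ethyl 2-{4-ethenyl-6-hydroxy-4-methyl-3-[3-(tert-butyldimethylsilyloxy)prop-1-en-2-yl]-2-[(triisopropylsilyl)oxy]cyclohexyl}prop-2-enoate (ring configuration as in the target) | C=C[C@@]1(C)C[C@H](O)[C@@H](C(=C)C(=O)OCC[Si](C)(C)C)[C@@H](O[Si](C(C)C)(C(C)C)C(C)C)[C@@H]1C(=C)CO[Si](C)(C)C(C)(C)C | intermediate
18 | methyl (4S)-2,2-dimethyl-1,3-dioxolane-4-carboxylate | COC(=O)[C@@H]1COC(C)(C)O1 | starting material
19 | (4S)-2,2-dimethyl-1,3-dioxolane-4-carbaldehyde | O=C[C@@H]1COC(C)(C)O1 | intermediate (not isolated)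
20 | (4R)-4-ethynyl-2,2-dimethyl-1,3-dioxolane | C#C[C@@H]1COC(C)(C)O1 | intermediate
21 | methyl 2-[(4R)-2,2-dimethyl-1,3-dioxolan-4-yl]prop-2-enoate | COC(=O)C(=C)[C@@H]1COC(C)(C)O1 | intermediate
22 | 2-[(4R)-2,2-dimethyl-1,3-dioxolan-4-yl]prop-2-enoic acid | OC(=O)C(=C)[C@@H]1COC(C)(C)O1 | intermediate
23 | fully protected target (C6 ester of 17 with 22) | C=C[C@@]1(C)C[C@H](OC(=O)C(=C)[C@@H]2COC(C)(C)O2)[C@@H](C(=C)C(=O)OCC[Si](C)(C)C)[C@@H](O[Si](C(C)C)(C(C)C)C(C)C)[C@@H]1C(=C)CO[Si](C)(C)C(C)(C)C | intermediate
24 | 2-(trimethylsilyl)ethyl ester, triisopropylsilyl ether of the target | C=C[C@@]1(C)C[C@H](OC(=O)C(=C)[C@@H](O)CO)[C@@H](C(=C)C(=O)OCC[Si](C)(C)C)[C@@H](O[Si](C(C)C)(C(C)C)C(C)C)[C@@H]1C(=C)CO | intermediate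
25 | 2-[(1S,2S,3S,4R,6S)-6-{[(3R)-3,4-dihydroxy-2-methylidenebutanoyl]oxy}-4-ethenyl-2-hydroxy-3-(3-hydroxyprop-1-en-2-yl)-4-methylcyclohexyl]prop-2-enoic acid | C=C[C@@]1(C)C[C@H](OC(=O)C(=C)[C@@H](O)CO)[C@@H](C(=C)C(=O)O)[C@@H](O)[C@@H]1C(=C)CO | target

**Step count**

Total: 18 steps. Longest linear sequence: 12 steps (steps 1, 2, 3, 7, 8, 9, 10, 11, 12, 16, 17, 18; the branch through steps 4, 5, 6 is equally long).

**Steps most likely to fail, each with a fallback**

1. Step 8 (proposed new method). What may go wrong: insufficient face discrimination in the methanol capture, so that both configurations of the ketal carbon form and the adduct is obtained with low enantiomeric purity. Fallback with known chemistry: setting out from 11, the oxidation is run with PhI(OAc)2 in MeOH (0 to 40 °C), the established achiral route to mixed-ketal masked o-benzoquinones. Compound 12 then forms together with the mirror-image (4R)-masked o-benzoquinone F1 as a racemate. On warming, 12 cyclizes to 13 and F1 cyclizes to the mirror-image tricyclic adduct F2 by the same cycloaddition. Adduct 13 is separated from F2 by preparative chromatography on a chiral stationary phase, and the route is rejoined at 13.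

2. Step 12. What may go wrong: the ruthenium methylidene fails to engage the trisubstituted, ester-bearing bridge alkene, or the ring-opened carbene recloses faster than it is trapped by ethene. Fallback: setting out from 16, Et3SiOTf/2,6-lutidine protects the free hydroxyl and gives the bicyclic triethylsilyl ether F3 . Ozonolysis of F3 (O3, CH2Cl2/MeOH, −78 °C; Me2S) cleaves the bridge alkene and, knowingly, also the exocyclic methylene, and gives the ring-opened tricarbonyl compound F4 , which carries an aldehyde, an α-keto ester and a silyloxymethyl ketone. Threefold Wittig methylenation of F4 (Ph3P=CH2, THF, −78 to 0 °C) rebuilds the ethenyl, acrylate and methylidene groups and gives the monocyclic triethylsilyl ether F5 , the 6-O-triethylsilyl derivative of 17. PPTS in MeOH at 0 °C removes the triethylsilyl group of F5 and the route comes back at 17.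

3. Step 7. What may go wrong: alkylation at the other hydroxyl or at both, or erosion of the silyl dienol ether under the coupling conditions. Fallback: setting out from 3, O-methylation (MeI, K2CO3, DMF) gives 2-(trimethylsilyl)ethyl 3-formyl-4-methoxy-5-methylbenzoate F6 . Baeyer–Villiger oxidation of F6 (mCPBA, CH2Cl2) gives 2-(trimethylsilyl)ethyl 3-(formyloxy)-4-methoxy-5-methylbenzoate F7 . Brief treatment of F7 with K2CO3/MeOH cleaves the formate and gives 2-(trimethylsilyl)ethyl 3-hydroxy-4-methoxy-5-methylbenzoate F8 . Phenol F8 is then oxidized in CH2Cl2 in the presence of alcohol 10 (excess, recoverable), so that the alcohol itself is captured at the methoxy-bearing ring carbon; this gives 12 directly and the route comes back at 12, which cyclizes to 13 as in step 8. With the chiral reagent the antipodal (S,S)-iodane would be used here, because the incoming and the resident alkoxy group have exchanged roles; with PhI(OAc)2 the separation described for step 8 applies.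

**Further compounds**

F1 | step 8 | mirror-image (4R)-masked o-benzoquinone (enantiomer of 12) | C1=C(C)[C@@](OC)(OCC(=C)/C=C/O[Si](C(C)C)(C(C)C)C(C)C)C(=O)C=C1C(=O)OCC[Si](C)(C)C
F2 | step 8 | mirror-image tricyclic adduct (enantiomer of 13) | C1[C@]2(C)[C@@](OC)(O3)C(=O)[C@H](C=1C(=O)OCC[Si](C)(C)C)[C@H](O[Si](C(C)C)(C(C)C)C(C)C)[C@H]2C(=C)C3
F3 | step 12 | bicyclic triethylsilyl ether (7-O-triethylsilyl derivative of 16) | C1[C@@]2(C)C[C@H](O[Si](CC)(CC)CC)[C@@H](C=1C(=O)OCC[Si](C)(C)C)[C@@H](O[Si](C(C)C)(C(C)C)C(C)C)[C@@H]2C(=C)CO[Si](C)(C)C(C)(C)C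
F4 | step 12 | ring-opened tricarbonyl compound: 2-(trimethylsilyl)ethyl 2-oxoacetate bearing the cyclohexane with 4-formyl, 4-methyl, 3-[(tert-butyldimethylsilyloxy)acetyl], 2-triisopropylsilyloxy and 6-triethylsilyloxy groups | O=C[C@@]1(C)C[C@H](O[Si](CC)(CC)CC)[C@@H](C(=O)C(=O)OCC[Si](C)(C)C)[C@@H](O[Si](C(C)C)(C(C)C)C(C)C)[C@@H]1C(=O)CO[Si](C)(C)C(C)(C)C
F5 | step 12 | monocyclic triethylsilyl ether (6-O-triethylsilyl derivative of 17) | C=C[C@@]1(C)C[C@H](O[Si](CC)(CC)CC)[C@@H](C(=C)C(=O)OCC[Si](C)(C)C)[C@@H](O[Si](C(C)C)(C(C)C)C(C)C)[C@@H]1C(=C)CO[Si](C)(C)C(C)(C)C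
F6 | step 7 | 2-(trimethylsilyl)ethyl 3-formyl-4-methoxy-5-methylbenzoate | C[Si](C)(C)CCOC(=O)c1cc(C)c(OC)c(C=O)c1
F7 | step 7 | 2-(trimethylsilyl)ethyl 3-(formyloxy)-4-methoxy-5-methylbenzoate | C[Si](C)(C)CCOC(=O)c1cc(C)c(OC)c(OC=O)c1
F8 | step 7 | 2-(trimethylsilyl)ethyl 3-hydroxy-4-methoxy-5-methylbenzoate | C[Si](C)(C)CCOC(=O)c1cc(C)c(OC)c(O)c1
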